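Two questions came before the meeting, both about the rate at one mark of conversion in the flask.

common to all: left-handed substrate 10 mM; right-handed substrate 10 mM

| run | partner | precatalyst | remark |
|---|---|---|---|
| red | 1 equiv | 1.5 mol% | run made earlier |
| teal | 1 equiv | 6 mol% | run made earlier |
| ochre | 2 equiv | 3 mol% | run made earlier |
| flask | 1.00 equiv | 3 mol% |  |

| run | time / h | left-handed product / % | left-handed substrate / % |
|---|---|---|---|
| red | 2.00 | 4 | 46 |
| red | 4.00 | 12 | 40 |
| red | 6.00 | 19 | 31 |
| red | 8.00 | 23 | 29 |
| red | 10.0 | 28 | 24 |
| red | 12.0 | 32 | 22 |
| teal | 2.00 | 16 | 36 |
| teal | 4.00 | 25 | 24 |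
| teal | 6.00 | 31 | 15 |
| teal | 8.00 | 37 | 15 |
| teal | 10.0 | 37 | 13 |
| teal | 12.0 | 40 | 10 |
| ochre | 1.00 | 8 | 43 |
| ochre | 3.00 | 30 | 15 |
| ochre | 6.00 | 40 | 5 |
| ochre | 8.00 | 47 | 2 |
| ochre | 12.0 | 50 | 2 |

(standard deviation of a reading: 1.5 percentage points)

- catalyst is single-handed; left-handed substrate and right-handed substrate are mirror images of each other, charged as a racemate, each of them at the stated concentration

- factor on the rate of making left-handed product when 5.0% of the left-handed substrate and right-handed substrate together are converted if partner is charged twice over
- factor on the rate when 5.0% of the left-handed substrate and right-handed substrate together are converted if precatalyst is charged at 30 mol% instead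

The first speaker pointed out that in the red run the left-handed product grew by a factor of 3.00 from 2.00 h to 4.00 h, more than the factor of 2 on the time, so the catalyst was still growing (an induction period). She proposed that early product goes as the square of time. On that law the first readings reach the mark at 2.24 h in red and 1.12 h in teal. A factor of 4.00 on the loading thus gave a factor of 2.00 on the time, which she read as a square root.

The second speaker added the ochre run, which has the flask's loading but 2 equiv of partner, and read 0.791 h from it. The meeting then carried red to the flask's loading and got 1.58 h for the ramp time, the time the flask takes to reach the mark. Under the square law the rate at the mark goes as one over this time. So the meeting's own reckoning gave 2.00 for partner and, with a ramp time of 0.500 h at the larger loading, 3.16 for precatalyst. The chair noted that the partner figure rests on the first readings of red and ochre and the precatalyst figure on those of red and teal, each reading with a scatter of 1.5 percentage points.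

The forecast stood at 2.6 and 3.5, noting that “induction shrinks this”. It parts from the meeting on partner, being higher.

    partner + catalyst + right-handed substrate → catalyst + right-handed product (k = 5800 L² mol⁻² h⁻¹)
    partner + precatalyst → catalyst + spent reagent (k = 22.0 L mol⁻¹ h⁻¹)
    partner + catalyst + left-handed substrate → catalyst + left-handed product (k = 1.50 × 10⁵ L² mol⁻² h⁻¹)

The flask gives 2.12 for partner and 3.33 for precatalyst. It reaches the mark at 1.57 h, and at 1.00 h its catalyst stands at 19.4% of the charge, with 80.6% still precatalyst. With twice the flask's precatalyst, the ramp time becomes 1.12 h, a factor of 0.709 on 1.58 h, and the simulated factor on the time to the mark is 0.697.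

Readings and results come from a simulation with constants of no real substance, noise included.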